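Time is what to watch, so follow Tuesday's run hour by hour; the new flask repeats it with half of the first nucleophile, and you may stop it at any time up to 15 d.

- Tuesday's: substrate 0.80 M; first nucleophile 3 equiv; solid second nucleophile 1 equiv; run made earlier
- flask: substrate 0.80 M; first nucleophile 1.50 equiv; solid second nucleophile 1.00 equiv; time 15 d

Tuesday's run (percent of the substrate charged): time / h: target / % = 3.00: 18.2; 5.00: 26.3; 8.00: 30.7; 12.0: 35.0; 20.0: 35.4; 40.0: 33.6

(standard deviation of a reading: 0.5 percentage points)

- at the start none of the solid second nucleophile is in solution

* the best time, 15 d at the latest, for target
* the amount of target, in percent of the substrate charged, at that time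
* earliest time at which at least nineteen twentieths of that best amount are there, in d
* latest time at which they still are, in d

In the first hours of Tuesday's run target climbs, reaching 18.2% at 3.00 h. If you treat this as a first-order rise towards the highest reading, 35.4%, you get a clock of 0.241 h⁻¹.

My assumption for the middle of the run is that this clock belongs to a slow first step of the substrate (the rate-limiting step), and that what this step makes then chooses between the first nucleophile and a path that needs none. The balance of substrate then says that whatever does not become target becomes something else. So divide the target fraction by the remaining fraction, and divide that by the charged concentration of first nucleophile. Taken at the highest reading, with its scatter, this is the capture ratio 0.228 M⁻¹.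

At the end of Tuesday's run target sinks from 35.4% to 33.6% over the last readings, a loss of 0.00261 h⁻¹, which is far slower than the rise.

For the new flask, my reckoning takes the charged 1.20 M of first nucleophile, which gives odds of 0.274 and a target share of 21.5%. With both clocks kept, my estimate puts the peak at 0.792 d and the asked band from 0.519 d to 1.59 d.

The forecast differs: 35% at 1.8 d, with the band from 0.9 d to 3.5 d. Its ground for the timing is this: “Assuming first-order dependence on the first nucleophile, halving it, plus its depletion, slows formation to about 0.1/h.”

The flask gives 21.4% at 0.755 d, with the band from 0.427 d to 1.61 d.

    substrate → intermediate (k = 0.230 h⁻¹)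
    first nucleophile + intermediate → target (k = 9.10 M⁻¹ h⁻¹)
    second nucleophile + intermediate → other capture product (k = 37.0 M⁻¹ h⁻¹)
    intermediate → solvolysis product (k = 33.0 h⁻¹)
    substrate + intermediate → side product (k = 0.0450 M⁻¹ h⁻¹)
    target ⇌ isomer of the product (K = 0.980, k = 0.00350 h⁻¹)
    solid second nucleophile ⇌ second nucleophile, rate k7*(cs7 - [second nucleophile]) while solid is left; crystals form when [second nucleophile] > cs7 (solubility = 0.370 M, k = 0.0250 h⁻¹)

Now carry the capture ratio to the neighbouring flask, with 0.20 M of substrate and the same equivalents. Its first nucleophile is charged at 0.300 M, so 0.228 M⁻¹ gives odds of 0.0685 and a target share of 6.41%. That neighbour's best is 6.78%. At its end it holds 3.93% of target and 89.4% of solvolysis product.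

The earlier runs and the new flask are calculated with constants of no real substance, and the scatter is random.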